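## The problem

The target is the lactate-side monomethyl ester of lithospermic acid. It is a trans-2,3-disubstituted 2,3-dihydrobenzofuran with a 3,4-dihydroxyphenyl group at C2, a free carboxylic acid at C3 and a hydroxyl at C7. Its C4 carries an (E)-propenoate that acylates the secondary oxygen of methyl (R)-3-(3,4-dihydroxyphenyl)lactate. The benzene ring of the benzofuran is substituted on four contiguous carbons (C3a, C4, C7, C7a), so the C4 side chain must be placed next to the C3 substituent with full regiocontrol. C2 and C3 are adjacent and trans; C3 is benzylic and alpha to a carboxyl group, so it can be equilibrated and a correctly set C2 fixes C3 by thermodynamics. The lactate centre lies beyond the cinnamate and an aromatic ring, out of reach of the ring centres, and needs its own source of asymmetry. The two carboxyl groups must end in different states (acid at C3, methyl ester on the lactate), and the closing steps are limited by five phenols, a cinnamate alkene that rules out hydrogenolysis, a base-sensitive acyloxy ester beside a methyl ester, and a C2–O1 benzylic ether that strong acid can ionise. The enabling feature is the lactate carbon itself: it carries an acyloxy oxygen and a carboxyl carbon, the alpha-acyloxy carbonyl array that a Passerini coupling assembles from an aldehyde (carbon and oxygen), an isocyanide (carboxyl carbon) and a carboxylic acid (acyl group).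

## Retrosynthesis

**25 to 24.** The last operation cuts the five O–benzyl bonds and the O–tert-butyl bond of 24. Hydrogenolysis is excluded by the alkene and by the C2–O1 benzylic ether. A Lewis acid with a non-basic cation trap cleaves aryl benzyl ethers and a tert-butyl ester at low temperature and spares methyl esters. Benzyl was preferred to silyl or acetal groups because it survives the carbene, the oxidative palladium step and hydroxide. The forward step must not ionise C2–O1 irreversibly.

**24 to 23 to 21.** The methyl ester carbon of 24 is traced back to an amide carbon. A plain secondary amide could not be solvolysed beside two esters, so the amide of 21 is the anilide of a convertible isocyanide. Acid closes it to N-acylindole 23 through methoxyindoline 22, and 23 is an acyl donor reactive enough for methanolysis under conditions that leave the cinnamate and tert-butyl esters alone.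

**21 to 14 + 18 + 19.** Two bonds at the lactate carbon are cut: the bond to its carboxyl carbon and the acyl–oxygen bond. The neighbouring cuts are an esterification of 14 with a separately made enantiopure hydroxy ester, and a cut at the C4–vinyl bond with an acrylate that already carries the lactate. Both require the stereocentre to be bought or built in a separate sequence. The three-component cut makes both bonds and the centre from achiral 18 and 19 in one step. Compound 21 falls into one advanced acid and two simple pieces. The forward reaction needs catalyst-controlled facial selectivity and a single free carboxyl group, so the C3 carboxyl of 14 is a tert-butyl ester.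

**18 to 17 to 16 to 15.** The aldehyde is reached by oxidation of alcohol 17, which comes from reduction of benzyl ester 16, the exhaustive benzylation product of acid 15. The aldehyde is made last and used at once because arylacetaldehydes enolise and condense on storage.

**14 to 13 to 12.** The two carboxyl groups exchange roles. The free cinnamic acid of 14 goes back to the methyl ester of 13, and the tert-butyl ester of 13 goes back to the free C3 acid of 12. This detour is the price of using the C3 acid as a directing group in the step before and silencing it in the step after. Methyl against tert-butyl gives a reliable hydroxide selectivity.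

**12 to 10 + 11.** The C4–vinyl bond is cut. Electrophilic substitution of the ring would go para to O1 (C5) or onto the more electron-rich catechol ring. The C3 carboxylate instead directs palladium to C4, the only ortho C–H bond of this phenylacetic acid (the other ortho position is C7a). Acid 10 has no substituent at C4, and acrylate 11 is a commodity.

**10 to 9 to 8 to 7.** The C2–C3 bond is cut. It forms by insertion of an aryl(ester) carbene into the benzylic ether C–H bond of 7, which also closes the dihydrofuran ring. The chiral dirhodium catalyst chooses between the two benzylic hydrogens and sets C2. The kinetic cis ester 8 is epimerised at C3 to trans ester 9 and saponified to 10. The precursor 7 has no stereocentre.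

**7 to 6 to 4 + 5, 4 to 2 + 3, 2 to 1.** Diazo transfer takes 7 back to arylacetate 6. The aryl–CH2 bond of 6 is cut to aryl bromide 4 and the zinc enolate of bromoacetate 5. The benzylic ether of 4 is cut to bromophenol 2 and chloride 3, and 2 comes from ortho-bromination of 1. This reaches the arylacetate in three steps without an allyl-Claisen-oxidation sequence.

## Roads not taken

**Alternative 1:** Three bonds of the benzofuran benzene ring (C3a–C7a, C4–C5, C6–C7) are cut. Forward, the ynol-ether diyne A1 and ethyne would combine under Cp*RuCl(cod), chloro(1,5-cyclooctadiene)(pentamethylcyclopentadienyl)ruthenium, in a (2+2+2) cycloaddition. This closes the benzene and dihydrofuran rings together and gives A2, with silicon at C4 and boron at C7.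
- Merits: the tether fixes every ring position without a directing group, and the two handles are orthogonal (ipso-halogenation and Heck at C4, oxidation at C7). On regiochemical certainty it is at least as good as the chosen plan.
- Weak points: A1 is a boryl alkynyl ether of a secondary benzylic alcohol, a thermally and hydrolytically fragile class. Its two stereocentres must be built in an open chain first. Ethyne must outcompete diyne self-coupling. The C3 carbon arrives as a silyloxymethyl group and needs deprotection and two oxidations through an epimerisable aldehyde.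
- Comparison: the route to a cinnamic acid like 14 would be clearly longer, and the lactate problem is untouched. The chosen plan answers the regiochemistry with carboxylate direction to the single ortho C–H bond of 10.

**Alternative 2:** The O1–C2 bond is cut. Forward, a chiral phosphoric acid would ionise the para-hydroxybenzylic alcohol A3 (an aldol adduct, used as a stereoisomer mixture) to quinone methide A4. The ortho phenol oxygen closes onto the methide carbon in a 5-exo fashion to give A5.
- Merits: no diazo compound and no rhodium. The pieces are a cheap arylacetate and a benzaldehyde, and the trans relationship is again thermodynamic. In reagent cost and step count to the ring it could beat steps 1 to 6.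
- Weak points: the bond is formed by an ionisation that the product can undergo again, so the C2 configuration can erode under the conditions that create it. A3 can dehydrate or undergo retro-aldol cleavage. The catechol of the C2 aryl group must be differentiated (free 4-hydroxyl, protected 3-hydroxyl), which breaks the uniform benzyl scheme.
- Comparison: A5 still needs the C4 olefination and the whole lactate end-game. The chosen plan sets against the cheaper ring synthesis an irreversible C–H insertion whose C2 centre, once set, is not in equilibrium with an achiral intermediate.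

**Alternative 3:** The C3–C3a and O1–C2 bonds are cut. Forward, bromophenol A6 and the (E)-cinnamyl silyl ether A7 would combine under Pd(OAc)2, 2,2'-bis(diphenylphosphino)-1,1'-binaphthyl of the required handedness and Ag2CO3. The aryl group adds to the alkene carbon remote from the catechol ring and the phenoxide to the benzylic carbon, giving A8.
- Merits: it is the most convergent ring synthesis of the four, and the C4 carbon is already present as an aldehyde. Neither C–H olefination nor the ester exchange of steps 8 and 9 would be needed. In step count to the ring it is better than the chosen plan.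
- Weak points: after carbopalladation of an acyclic alkene, beta-hydride elimination to the Heck product normally outruns C–O bond formation, and oxyarylation is reliable mainly on cyclic alkenes. Two stereocentres and the regiochemistry would all rest on one step with little precedent for enantiocontrol. The C3 carbon again needs adjustment of its oxidation level.
- Comparison: the chosen plan is longer to 14, but each ring-forming and stereo-defining operation is of a type established on 2-aryl-2,3-dihydrobenzofuran-3-carboxylates, and C3 is corrected by equilibration.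

All three alternatives put the strategic weight on the ring and leave the lactate ester to a later esterification. The chosen plan puts it on the one stereocentre that the ring cannot control.

Key step: step 13

Assumption: the (R)-tert-leucinate dirhodium catalyst of step 5 is the enantiomer expected to give the (2S) ring centre; the sense of induction on this substrate has to be confirmed, and the mirror-image catalyst would be used if it is opposite. For the phosphoric acid of step 13, the enantiomer that gives the (R) lactate centre is meant, and the sense of induction has to be confirmed there too.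

## Route

Step 1
Reactants: 1 2-(benzyloxy)phenol
Product: 2 2-(benzyloxy)-6-bromophenol
Conditions: t-BuNH2, Br2, toluene, −30 °C; then 1, CH2Cl2, −78 °C → rt
Reagents that add atoms: bromine, BrBr
Why: Amine-mediated ortho-bromination of a phenol; the N-bromoamine formed in the flask delivers bromine to the free position next to the hydroxyl through a hydrogen-bonded pair, and the other ortho position is blocked by the benzyloxy group.

Step 2
Reactants: 2 2-(benzyloxy)-6-bromophenol; 3 4-(chloromethyl)-1,2-bis(benzyloxy)benzene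
Product: 4 1-(benzyloxy)-2-{[3,4-bis(benzyloxy)phenyl]methoxy}-3-bromobenzene
Conditions: K2CO3, KI (cat.), DMF, 60 °C
Reagents that add atoms: none
Why: Williamson ether synthesis; the phenoxide of 2, made more acidic by the ortho bromine, displaces the activated benzylic chloride with Finkelstein assistance from iodide.

Step 3
Reactants: 4 1-(benzyloxy)-2-{[3,4-bis(benzyloxy)phenyl]methoxy}-3-bromobenzene; 5 methyl bromoacetate
Product: 6 methyl 2-[3-(benzyloxy)-2-{[3,4-bis(benzyloxy)phenyl]methoxy}phenyl]acetate
Conditions: 5, Zn dust, TMSCl (cat.), THF, 40 °C (gives BrZnCH2CO2Me); then 4, Pd2(dba)3 (1 mol %), 2-dicyclohexylphosphino-2',4',6'-triisopropylbiphenyl (XPhos, 4 mol %), THF, 60 °C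
Reagents that add atoms: none
Why: Negishi-type cross-coupling of a Reformatsky reagent with an aryl bromide (palladium-catalysed alpha-arylation of an ester zinc enolate); the neutral zinc enolate tolerates the benzyl ethers and does not deprotonate the benzylic ether methylene.

Step 4
Reactants: 6 methyl 2-[3-(benzyloxy)-2-{[3,4-bis(benzyloxy)phenyl]methoxy}phenyl]acetate
Product: 7 methyl 2-[3-(benzyloxy)-2-{[3,4-bis(benzyloxy)phenyl]methoxy}phenyl]-2-diazoacetate
Conditions: 4-acetamidobenzenesulfonyl azide, DBU, MeCN, 0 °C → rt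
Reagents that add atoms: 4-acetamidobenzenesulfonyl azide, CC(=O)Nc1ccc(cc1)S(=O)(=O)N=[N+]=[N-]
Why: Regitz diazo transfer; DBU deprotonates the methylene activated by aryl and ester, and the sulfonyl azide hands over the diazo group, the standard entry to aryldiazoacetates.

Step 5
Reactants: 7 methyl 2-[3-(benzyloxy)-2-{[3,4-bis(benzyloxy)phenyl]methoxy}phenyl]-2-diazoacetate
Product: 8 methyl (2S,3R)-7-(benzyloxy)-2-[3,4-bis(benzyloxy)phenyl]-2,3-dihydrobenzofuran-3-carboxylate (cis)
Conditions: Rh2(R-PTTL)4, dirhodium tetrakis[N-phthaloyl-(R)-tert-leucinate] (1 mol %), toluene, −60 → −20 °C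
Reagents that add atoms: none
Why: Intramolecular 1,5 C–H insertion of a donor/acceptor dirhodium carbene into the benzylic ether C–H bond forms C2–C3 and closes the dihydrofuran ring; the chiral carboxylate ligands select one of the two enantiotopic benzylic hydrogens and so set C2, and catalysts of this family give the cis ester kinetically, which the next step corrects.

Step 6
Reactants: 8 methyl (2S,3R)-7-(benzyloxy)-2-[3,4-bis(benzyloxy)phenyl]-2,3-dihydrobenzofuran-3-carboxylate
Product: 10 (2S,3S)-7-(benzyloxy)-2-[3,4-bis(benzyloxy)phenyl]-2,3-dihydrobenzofuran-3-carboxylic acid, via trans methyl ester 9 (not isolated)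
Conditions: NaOMe (0.2 equiv), MeOH/THF, rt; then aq. NaOH, 45 °C; 1 M HCl
Reagents that add atoms: water, O
Why: Enolate-mediated epimerisation at C3 moves the ester to the face opposite the C2 aryl group (thermodynamic trans isomer) while C2 is untouched, and saponification in the same flask gives the acid; epimerisation is done before hydroxide is added because the carboxylate no longer enolises.

Step 7
Reactants: 10 (2S,3S)-7-(benzyloxy)-2-[3,4-bis(benzyloxy)phenyl]-2,3-dihydrobenzofuran-3-carboxylic acid; 11 methyl acrylate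
Product: 12 (2S,3S)-7-(benzyloxy)-2-[3,4-bis(benzyloxy)phenyl]-4-[(E)-3-methoxy-3-oxoprop-1-en-1-yl]-2,3-dihydrobenzofuran-3-carboxylic acid
Conditions: Pd(OAc)2 (5 mol %), N-acetyl-L-isoleucine (10 mol %), KHCO3, O2 (1 atm), tert-amyl alcohol, 85 °C
Reagents that add atoms: none
Why: Carboxylate-directed C–H olefination of a phenylacetic acid (oxidative Heck, Fujiwara–Moritani type); the C3 carboxylate guides divalent palladium to C4, the only ortho C–H bond, the amino acid ligand speeds C–H cleavage, syn insertion and beta-hydride elimination give the E alkene, and oxygen reoxidises zerovalent palladium.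

Step 8
Reactants: 12 (2S,3S)-7-(benzyloxy)-2-[3,4-bis(benzyloxy)phenyl]-4-[(E)-3-methoxy-3-oxoprop-1-en-1-yl]-2,3-dihydrobenzofuran-3-carboxylic acid
Product: 13 tert-butyl (2S,3S)-7-(benzyloxy)-2-[3,4-bis(benzyloxy)phenyl]-4-[(E)-3-methoxy-3-oxoprop-1-en-1-yl]-2,3-dihydrobenzofuran-3-carboxylate
Conditions: O-tert-butyl-N,N'-diisopropylisourea, CH2Cl2, rt → 40 °C
Reagents that add atoms: O-tert-butyl-N,N'-diisopropylisourea, CC(C)N=C(NC(C)C)OC(C)(C)C
Why: Isourea esterification; the acid protonates the isourea and the tert-butyl group is transferred within the ion pair, a neutral method suited to a hindered acid that causes no epimerisation at C3.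

Step 9
Reactants: 13 tert-butyl (2S,3S)-7-(benzyloxy)-2-[3,4-bis(benzyloxy)phenyl]-4-[(E)-3-methoxy-3-oxoprop-1-en-1-yl]-2,3-dihydrobenzofuran-3-carboxylate
Product: 14 (E)-3-[(2S,3S)-7-(benzyloxy)-2-[3,4-bis(benzyloxy)phenyl]-3-(tert-butoxycarbonyl)-2,3-dihydrobenzofuran-4-yl]acrylic acid
Conditions: LiOH·H2O, THF/MeOH/H2O, 0 °C → rt; 1 M HCl
Reagents that add atoms: water, O
Why: Chemoselective saponification; hydroxide attacks the unhindered methyl cinnamate, while the tert-butyl ester at the hindered C3 position resists acyl substitution, and the trans ring is the stable isomer under base.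

Step 10
Reactants: 15 3,4-dihydroxyphenylacetic acid
Product: 16 benzyl 2-[3,4-bis(benzyloxy)phenyl]acetate
Conditions: BnBr, K2CO3, DMF, 60 °C
Reagents that add atoms: benzyl bromide, BrCc1ccccc1
Why: Exhaustive O-alkylation (Williamson etherification of both phenoxides and alkylation of the carboxylate) in one operation.

Step 11
Reactants: 16 benzyl 2-[3,4-bis(benzyloxy)phenyl]acetate
Product: 17 2-[3,4-bis(benzyloxy)phenyl]ethanol
Conditions: LiAlH4, THF, 0 °C; aqueous work-up
Reagents that add atoms: none
Why: Hydride reduction of the ester to the primary alcohol; aryl benzyl ethers are inert to LiAlH4.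

Step 12
Reactants: 17 2-[3,4-bis(benzyloxy)phenyl]ethanol
Product: 18 2-[3,4-bis(benzyloxy)phenyl]acetaldehyde
Conditions: Dess–Martin periodinane, CH2Cl2, 0 °C → rt; Na2S2O3/NaHCO3 work-up
Reagents that add atoms: none
Why: Dess–Martin oxidation stops at the aldehyde under near-neutral conditions, which limits enolisation and self-condensation of the arylacetaldehyde; 18 is used at once.

Step 13
Reactants: 14 (E)-3-[(2S,3S)-7-(benzyloxy)-2-[3,4-bis(benzyloxy)phenyl]-3-(tert-butoxycarbonyl)-2,3-dihydrobenzofuran-4-yl]acrylic acid; 18 2-[3,4-bis(benzyloxy)phenyl]acetaldehyde; 19 1-(2,2-dimethoxyethyl)-2-isocyanobenzene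
Product: 21 tert-butyl (2S,3S)-7-(benzyloxy)-2-[3,4-bis(benzyloxy)phenyl]-4-[(E)-3-{[(2R)-3-[3,4-bis(benzyloxy)phenyl]-1-{[2-(2,2-dimethoxyethyl)phenyl]amino}-1-oxopropan-2-yl]oxy}-3-oxoprop-1-en-1-yl]-2,3-dihydrobenzofuran-3-carboxylate, via acyl imidate 20 (not isolated)
Conditions: 3,3'-bis(2,4,6-triisopropylphenyl)-1,1'-binaphthyl-2,2'-diyl hydrogen phosphate (10 mol %, enantiomer chosen for the (R) lactate centre), CHCl3 (0.05 M), 0 °C → rt, slow addition of 18
Reagents that add atoms: none
Why: The phosphoric acid holds acid 14 and aldehyde 18 in a hydrogen-bonded assembly that activates the aldehyde carbon and keeps the carboxylate near; the isocyanide carbon of 19 adds to that carbon (lactate carbon to carboxyl carbon bond), the nitrilium ion is trapped by the carboxylate as imidate 20, and a Mumm-type 1,4 oxygen-to-oxygen acyl shift onto the new alkoxide makes the acyl–oxygen bond and frees the catalyst. The closest known reaction type is the chiral phosphoric acid-catalysed enantioselective Passerini three-component reaction of aliphatic aldehydes, carboxylic acids and isocyanides. No ring is closed. The one new stereocentre, the lactate carbon, is set (R) by the catalyst, whose 3,3'-aryl groups shield one face of the bound aldehyde during isocyanide attack. C2 and C3 of 14 lie beyond the cinnamate and an arene and can neither help nor oppose, so a wrong-face product would be a separable diastereomer. The step needs discrimination between two carboxyl groups, which the tert-butyl ester at C3 secures. It also needs the catalysed path to outrun the uncatalysed coupling, which is favoured by high dilution, low temperature, the weakly nucleophilic aryl isocyanide and slow addition of 18. The acetal of 19 and the C2–O1 ether of 14 are inert to an acid of this strength.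

Step 14
Reactants: 21 tert-butyl (2S,3S)-7-(benzyloxy)-2-[3,4-bis(benzyloxy)phenyl]-4-[(E)-3-{[(2R)-3-[3,4-bis(benzyloxy)phenyl]-1-{[2-(2,2-dimethoxyethyl)phenyl]amino}-1-oxopropan-2-yl]oxy}-3-oxoprop-1-en-1-yl]-2,3-dihydrobenzofuran-3-carboxylate
Product: 23 tert-butyl (2S,3S)-7-(benzyloxy)-2-[3,4-bis(benzyloxy)phenyl]-4-[(E)-3-{[(2R)-3-[3,4-bis(benzyloxy)phenyl]-1-(1H-indol-1-yl)-1-oxopropan-2-yl]oxy}-3-oxoprop-1-en-1-yl]-2,3-dihydrobenzofuran-3-carboxylate, via methoxyindoline 22 (not isolated)
Conditions: (+)-camphor-10-sulfonic acid (10 mol %), quinoline (10 mol %), toluene, 70 °C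
Reagents that add atoms: none
Why: Acid-catalysed activation of the convertible anilide: the acetal ionises to an oxocarbenium ion, the amide nitrogen closes the five-membered ring to 22, and loss of a second methanol aromatises it to the N-acylindole; the quinoline buffer keeps the medium too weakly acidic to cleave the tert-butyl ester or ionise C2–O1.

Step 15
Reactants: 23 tert-butyl (2S,3S)-7-(benzyloxy)-2-[3,4-bis(benzyloxy)phenyl]-4-[(E)-3-{[(2R)-3-[3,4-bis(benzyloxy)phenyl]-1-(1H-indol-1-yl)-1-oxopropan-2-yl]oxy}-3-oxoprop-1-en-1-yl]-2,3-dihydrobenzofuran-3-carboxylate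
Product: 24 tert-butyl (2S,3S)-7-(benzyloxy)-2-[3,4-bis(benzyloxy)phenyl]-4-[(E)-3-{[(2R)-3-[3,4-bis(benzyloxy)phenyl]-1-methoxy-1-oxopropan-2-yl]oxy}-3-oxoprop-1-en-1-yl]-2,3-dihydrobenzofuran-3-carboxylate
Conditions: MeOH, Et3N, CH2Cl2, 0 °C → rt
Reagents that add atoms: methanol, CO
Why: Methanolysis of an N-acylindole, whose nitrogen lone pair belongs to the aromatic ring so that the carbonyl behaves as an active acyl donor; it is far more electrophilic than the cinnamate and tert-butyl esters, and the weak amine base is chosen to spare the lactate alpha-hydrogen.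

Step 16
Reactants: 24 tert-butyl (2S,3S)-7-(benzyloxy)-2-[3,4-bis(benzyloxy)phenyl]-4-[(E)-3-{[(2R)-3-[3,4-bis(benzyloxy)phenyl]-1-methoxy-1-oxopropan-2-yl]oxy}-3-oxoprop-1-en-1-yl]-2,3-dihydrobenzofuran-3-carboxylate
Product: 25 (2S,3S)-2-(3,4-dihydroxyphenyl)-4-[(E)-3-{[(2R)-3-(3,4-dihydroxyphenyl)-1-methoxy-1-oxopropan-2-yl]oxy}-3-oxoprop-1-en-1-yl]-7-hydroxy-2,3-dihydrobenzofuran-3-carboxylic acid
Conditions: BCl3 (excess), pentamethylbenzene, CH2Cl2, −78 → −20 °C; MeOH quench, aqueous work-up
Reagents that add atoms: none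
Why: Lewis acid debenzylation with pentamethylbenzene as a non-coordinating trap for benzyl cations; the same reagent cleaves the tert-butyl ester by alkyl–oxygen fission, while the methyl ester, the acyloxy ester and the alkene are not attacked at low temperature and no stereocentre is involved.

## Compound list

1 | 2-(benzyloxy)phenol | Oc1ccccc1OCc1ccccc1 | starting material
2 | 2-(benzyloxy)-6-bromophenol | Oc1c(Br)cccc1OCc1ccccc1 | intermediate
3 | 4-(chloromethyl)-1,2-bis(benzyloxy)benzene | ClCc1ccc(OCc2ccccc2)c(OCc2ccccc2)c1 | starting material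
4 | 1-(benzyloxy)-2-{[3,4-bis(benzyloxy)phenyl]methoxy}-3-bromobenzene | Brc1cccc(OCc2ccccc2)c1OCc1ccc(OCc2ccccc2)c(OCc2ccccc2)c1 | intermediate
5 | methyl bromoacetate | COC(=O)CBr | starting material
6 | methyl 2-[3-(benzyloxy)-2-{[3,4-bis(benzyloxy)phenyl]methoxy}phenyl]acetate | COC(=O)Cc1cccc(OCc2ccccc2)c1OCc1ccc(OCc2ccccc2)c(OCc2ccccc2)c1 | intermediate
7 | methyl 2-[3-(benzyloxy)-2-{[3,4-bis(benzyloxy)phenyl]methoxy}phenyl]-2-diazoacetate | COC(=O)C(=[N+]=[N-])c1cccc(OCc2ccccc2)c1OCc1ccc(OCc2ccccc2)c(OCc2ccccc2)c1 | intermediate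
8 | methyl (2S,3R)-7-(benzyloxy)-2-[3,4-bis(benzyloxy)phenyl]-2,3-dihydrobenzofuran-3-carboxylate (cis) | c1ccc(OCc3ccccc3)c2c1[C@@H](C(=O)OC)[C@@H](c1ccc(OCc3ccccc3)c(OCc3ccccc3)c1)O2 | intermediate
9 | methyl (2S,3S)-7-(benzyloxy)-2-[3,4-bis(benzyloxy)phenyl]-2,3-dihydrobenzofuran-3-carboxylate (trans) | c1ccc(OCc3ccccc3)c2c1[C@H](C(=O)OC)[C@@H](c1ccc(OCc3ccccc3)c(OCc3ccccc3)c1)O2 | intermediate (not isolated)
10 | (2S,3S)-7-(benzyloxy)-2-[3,4-bis(benzyloxy)phenyl]-2,3-dihydrobenzofuran-3-carboxylic acid | c1ccc(OCc3ccccc3)c2c1[C@H](C(=O)O)[C@@H](c1ccc(OCc3ccccc3)c(OCc3ccccc3)c1)O2 | intermediate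
11 | methyl acrylate | C=CC(=O)OC | starting material
12 | (2S,3S)-7-(benzyloxy)-2-[3,4-bis(benzyloxy)phenyl]-4-[(E)-3-methoxy-3-oxoprop-1-en-1-yl]-2,3-dihydrobenzofuran-3-carboxylic acid | COC(=O)/C=C/c1ccc(OCc3ccccc3)c2c1[C@H](C(=O)O)[C@@H](c1ccc(OCc3ccccc3)c(OCc3ccccc3)c1)O2 | intermediate
13 | tert-butyl (2S,3S)-7-(benzyloxy)-2-[3,4-bis(benzyloxy)phenyl]-4-[(E)-3-methoxy-3-oxoprop-1-en-1-yl]-2,3-dihydrobenzofuran-3-carboxylate | COC(=O)/C=C/c1ccc(OCc3ccccc3)c2c1[C@H](C(=O)OC(C)(C)C)[C@@H](c1ccc(OCc3ccccc3)c(OCc3ccccc3)c1)O2 | intermediate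
14 | (E)-3-[(2S,3S)-7-(benzyloxy)-2-[3,4-bis(benzyloxy)phenyl]-3-(tert-butoxycarbonyl)-2,3-dihydrobenzofuran-4-yl]acrylic acid | OC(=O)/C=C/c1ccc(OCc3ccccc3)c2c1[C@H](C(=O)OC(C)(C)C)[C@@H](c1ccc(OCc3ccccc3)c(OCc3ccccc3)c1)O2 | intermediate
15 | 3,4-dihydroxyphenylacetic acid | O=C(O)Cc1ccc(O)c(O)c1 | starting material
16 | benzyl 2-[3,4-bis(benzyloxy)phenyl]acetate | O=C(Cc1ccc(OCc2ccccc2)c(OCc2ccccc2)c1)OCc1ccccc1 | intermediate
17 | 2-[3,4-bis(benzyloxy)phenyl]ethanol | OCCc1ccc(OCc2ccccc2)c(OCc2ccccc2)c1 | intermediate
18 | 2-[3,4-bis(benzyloxy)phenyl]acetaldehyde | O=CCc1ccc(OCc2ccccc2)c(OCc2ccccc2)c1 | intermediate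
19 | 1-(2,2-dimethoxyethyl)-2-isocyanobenzene | [C-]#[N+]c1ccccc1CC(OC)OC | starting material
20 | O-acyl imidate: mixed anhydride of acid 14 and (2R)-3-[3,4-bis(benzyloxy)phenyl]-N-[2-(2,2-dimethoxyethyl)phenyl]-2-hydroxypropanimidic acid | COC(Cc1ccccc1N=C(OC(=O)/C=C/c1ccc(OCc3ccccc3)c2c1[C@H](C(=O)OC(C)(C)C)[C@@H](c1ccc(OCc3ccccc3)c(OCc3ccccc3)c1)O2)[C@@H](Cc1ccc(OCc2ccccc2)c(OCc2ccccc2)c1)O)OC | intermediate (not isolated)
21 | tert-butyl (2S,3S)-7-(benzyloxy)-2-[3,4-bis(benzyloxy)phenyl]-4-[(E)-3-{[(2R)-3-[3,4-bis(benzyloxy)phenyl]-1-{[2-(2,2-dimethoxyethyl)phenyl]amino}-1-oxopropan-2-yl]oxy}-3-oxoprop-1-en-1-yl]-2,3-dihydrobenzofuran-3-carboxylate | O=C(Nc1ccccc1CC(OC)OC)[C@@H](Cc1ccc(OCc2ccccc2)c(OCc2ccccc2)c1)OC(=O)/C=C/c1ccc(OCc3ccccc3)c2c1[C@H](C(=O)OC(C)(C)C)[C@@H](c1ccc(OCc3ccccc3)c(OCc3ccccc3)c1)O2 | intermediate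
22 | tert-butyl (2S,3S)-7-(benzyloxy)-2-[3,4-bis(benzyloxy)phenyl]-4-[(E)-3-{[(2R)-3-[3,4-bis(benzyloxy)phenyl]-1-(2-methoxy-2,3-dihydro-1H-indol-1-yl)-1-oxopropan-2-yl]oxy}-3-oxoprop-1-en-1-yl]-2,3-dihydrobenzofuran-3-carboxylate (both epimers at the aminal carbon) | COC1Cc2ccccc2N1C(=O)[C@@H](Cc1ccc(OCc2ccccc2)c(OCc2ccccc2)c1)OC(=O)/C=C/c1ccc(OCc3ccccc3)c2c1[C@H](C(=O)OC(C)(C)C)[C@@H](c1ccc(OCc3ccccc3)c(OCc3ccccc3)c1)O2 | intermediate (not isolated)
23 | tert-butyl (2S,3S)-7-(benzyloxy)-2-[3,4-bis(benzyloxy)phenyl]-4-[(E)-3-{[(2R)-3-[3,4-bis(benzyloxy)phenyl]-1-(1H-indol-1-yl)-1-oxopropan-2-yl]oxy}-3-oxoprop-1-en-1-yl]-2,3-dihydrobenzofuran-3-carboxylate | O=C(n1ccc2ccccc12)[C@@H](Cc1ccc(OCc2ccccc2)c(OCc2ccccc2)c1)OC(=O)/C=C/c1ccc(OCc3ccccc3)c2c1[C@H](C(=O)OC(C)(C)C)[C@@H](c1ccc(OCc3ccccc3)c(OCc3ccccc3)c1)O2 | intermediate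
24 | tert-butyl (2S,3S)-7-(benzyloxy)-2-[3,4-bis(benzyloxy)phenyl]-4-[(E)-3-{[(2R)-3-[3,4-bis(benzyloxy)phenyl]-1-methoxy-1-oxopropan-2-yl]oxy}-3-oxoprop-1-en-1-yl]-2,3-dihydrobenzofuran-3-carboxylate | COC(=O)[C@@H](Cc1ccc(OCc2ccccc2)c(OCc2ccccc2)c1)OC(=O)/C=C/c1ccc(OCc3ccccc3)c2c1[C@H](C(=O)OC(C)(C)C)[C@@H](c1ccc(OCc3ccccc3)c(OCc3ccccc3)c1)O2 | intermediate
25 | (2S,3S)-2-(3,4-dihydroxyphenyl)-4-[(E)-3-{[(2R)-3-(3,4-dihydroxyphenyl)-1-methoxy-1-oxopropan-2-yl]oxy}-3-oxoprop-1-en-1-yl]-7-hydroxy-2,3-dihydrobenzofuran-3-carboxylic acid | COC(=O)[C@@H](Cc1ccc(O)c(O)c1)OC(=O)/C=C/c1ccc(O)c2c1[C@H](C(=O)O)[C@@H](c1ccc(O)c(O)c1)O2 | target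

## Step count and least certain steps

Total: 16 steps. Longest linear sequence: 13 steps (steps 1 to 9 and 13 to 16); the aldehyde branch (steps 10 to 12) is 3 steps.

**Step 13 (key step).** The most likely failure is poor facial selectivity, because the uncatalysed three-component coupling is fast in non-polar solvents and competes with the catalysed path. The aldehyde may also be lost to enolisation and self-aldol condensation before the isocyanide adds.
Fallback: the lactate centre is bought instead of made. The fallback sets out from acid 14 and returns at ester 24, so compounds 18 to 23 are not needed. Commercial 4-bromo-1,2-bis(benzyloxy)benzene is converted with magnesium into [3,4-bis(benzyloxy)phenyl]magnesium bromide F1. This opens commercial methyl (R)-glycidate at its methylene carbon under CuI catalysis (THF, −40 °C) to give methyl (2R)-3-[3,4-bis(benzyloxy)phenyl]-2-hydroxypropanoate F2, with the stereocentre untouched. Steglich esterification of F2 with 14 (N-(3-dimethylaminopropyl)-N'-ethylcarbodiimide hydrochloride, DMAP, CH2Cl2, 0 °C → rt) gives 24.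

**Step 5.** The electron-rich 3,4-bis(benzyloxy)benzyl C–H bond is strongly hydridic. Insertion may therefore be early and poorly differentiated by the catalyst, or may pass through hydride transfer and ion-pair collapse. Either would lower the enantioselectivity and the cis preference.
Fallback: stereocontrol is shared between a covalently bound auxiliary and the catalyst. The fallback sets out from ester 6 and returns at acid 10.
- Saponification (LiOH, THF/H2O) gives 2-[3-(benzyloxy)-2-{[3,4-bis(benzyloxy)phenyl]methoxy}phenyl]acetic acid F3.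
- Carbodiimide coupling with (S)-2-hydroxy-1-(pyrrolidin-1-yl)propan-1-one gives (2S)-1-oxo-1-(pyrrolidin-1-yl)propan-2-yl 2-[3-(benzyloxy)-2-{[3,4-bis(benzyloxy)phenyl]methoxy}phenyl]acetate F4.
- Diazo transfer as in step 4 gives (2S)-1-oxo-1-(pyrrolidin-1-yl)propan-2-yl 2-[3-(benzyloxy)-2-{[3,4-bis(benzyloxy)phenyl]methoxy}phenyl]-2-diazoacetate F5.
- Insertion with Rh2(DOSP)4, dirhodium tetrakis[N-(4-dodecylbenzenesulfonyl)prolinate] (enantiomer matched to the auxiliary), a combination known to favour the trans ring directly, gives (2S)-1-oxo-1-(pyrrolidin-1-yl)propan-2-yl (2S,3S)-7-(benzyloxy)-2-[3,4-bis(benzyloxy)phenyl]-2,3-dihydrobenzofuran-3-carboxylate F6. Its stereoisomers are diastereomers and can be separated.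
- Hydrolysis (LiOH, THF/H2O) releases the auxiliary and gives 10.

**Step 15.** The acylindole acidifies the lactate alpha-hydrogen, so base-mediated epimerisation is the main danger. Methanolysis at the cinnamate ester in competition with the acylindole is the second.
Fallback: a less basic, more nucleophilic oxygen nucleophile followed by O-alkylation. The fallback sets out from 23 and returns at 24. Lithium hydroperoxide (LiOH, H2O2, THF/H2O, 0 °C) cleaves the activated amide selectively to (2R)-3-[3,4-bis(benzyloxy)phenyl]-2-{[(E)-3-{(2S,3S)-7-(benzyloxy)-2-[3,4-bis(benzyloxy)phenyl]-3-(tert-butoxycarbonyl)-2,3-dihydrobenzofuran-4-yl}prop-2-enoyl]oxy}propanoic acid F7. Methylation with (trimethylsilyl)diazomethane (toluene/MeOH, 0 °C) then gives 24 without base.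

**Step 16.** Once the para-benzyloxy group of the C2 aryl ring is unmasked, the C2–O1 benzylic ether may ionise, with loss of the trans relationship or capture by the scavenger. The tert-butyl ester may also need warming beyond the range in which the methyl ester and the acyloxy ester are safe.
Fallback: a staged deprotection that separates the two events. The fallback sets out from 24 and returns at 25. Trifluoroacetic acid in CH2Cl2 at 0 °C removes only the tert-butyl group and gives (2S,3S)-7-(benzyloxy)-2-[3,4-bis(benzyloxy)phenyl]-4-[(E)-3-{[(2R)-3-[3,4-bis(benzyloxy)phenyl]-1-methoxy-1-oxopropan-2-yl]oxy}-3-oxoprop-1-en-1-yl]-2,3-dihydrobenzofuran-3-carboxylic acid F8. The debenzylation (BCl3, pentamethylbenzene, CH2Cl2) can then be run entirely at −78 °C to give 25.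

## Further compounds

F1 | step 13 | [3,4-bis(benzyloxy)phenyl]magnesium bromide | Br[Mg]c1ccc(OCc2ccccc2)c(OCc2ccccc2)c1
F2 | step 13 | methyl (2R)-3-[3,4-bis(benzyloxy)phenyl]-2-hydroxypropanoate | COC(=O)[C@H](O)Cc1ccc(OCc2ccccc2)c(OCc2ccccc2)c1
F3 | step 5 | 2-[3-(benzyloxy)-2-{[3,4-bis(benzyloxy)phenyl]methoxy}phenyl]acetic acid | OC(=O)Cc1cccc(OCc2ccccc2)c1OCc1ccc(OCc2ccccc2)c(OCc2ccccc2)c1
F4 | step 5 | (2S)-1-oxo-1-(pyrrolidin-1-yl)propan-2-yl 2-[3-(benzyloxy)-2-{[3,4-bis(benzyloxy)phenyl]methoxy}phenyl]acetate | C[C@H](OC(=O)Cc1cccc(OCc2ccccc2)c1OCc1ccc(OCc2ccccc2)c(OCc2ccccc2)c1)C(=O)N1CCCC1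
F5 | step 5 | (2S)-1-oxo-1-(pyrrolidin-1-yl)propan-2-yl 2-[3-(benzyloxy)-2-{[3,4-bis(benzyloxy)phenyl]methoxy}phenyl]-2-diazoacetate | C[C@H](OC(=O)C(=[N+]=[N-])c1cccc(OCc2ccccc2)c1OCc1ccc(OCc2ccccc2)c(OCc2ccccc2)c1)C(=O)N1CCCC1
F6 | step 5 | (2S)-1-oxo-1-(pyrrolidin-1-yl)propan-2-yl (2S,3S)-7-(benzyloxy)-2-[3,4-bis(benzyloxy)phenyl]-2,3-dihydrobenzofuran-3-carboxylate | c1ccc(OCc3ccccc3)c2c1[C@H](C(=O)O[C@@H](C)C(=O)N1CCCC1)[C@@H](c1ccc(OCc3ccccc3)c(OCc3ccccc3)c1)O2
F7 | step 15 | (2R)-3-[3,4-bis(benzyloxy)phenyl]-2-{[(E)-3-{(2S,3S)-7-(benzyloxy)-2-[3,4-bis(benzyloxy)phenyl]-3-(tert-butoxycarbonyl)-2,3-dihydrobenzofuran-4-yl}prop-2-enoyl]oxy}propanoic acid | OC(=O)[C@@H](Cc1ccc(OCc2ccccc2)c(OCc2ccccc2)c1)OC(=O)/C=C/c1ccc(OCc3ccccc3)c2c1[C@H](C(=O)OC(C)(C)C)[C@@H](c1ccc(OCc3ccccc3)c(OCc3ccccc3)c1)O2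
F8 | step 16 | (2S,3S)-7-(benzyloxy)-2-[3,4-bis(benzyloxy)phenyl]-4-[(E)-3-{[(2R)-3-[3,4-bis(benzyloxy)phenyl]-1-methoxy-1-oxopropan-2-yl]oxy}-3-oxoprop-1-en-1-yl]-2,3-dihydrobenzofuran-3-carboxylic acid | COC(=O)[C@@H](Cc1ccc(OCc2ccccc2)c(OCc2ccccc2)c1)OC(=O)/C=C/c1ccc(OCc3ccccc3)c2c1[C@H](C(=O)O)[C@@H](c1ccc(OCc3ccccc3)c(OCc3ccccc3)c1)O2
A1 | alternative 1 | tert-butyl{[(2R,3S)-3-[3,4-bis(benzyloxy)phenyl]-3-{[2-(4,4,5,5-tetramethyl-1,3,2-dioxaborolan-2-yl)ethynyl]oxy}-2-[2-(trimethylsilyl)ethynyl]propoxy]}dimethylsilane | C[Si](C)(C)C#C[C@H](CO[Si](C)(C)C(C)(C)C)[C@@H](c1ccc(OCc2ccccc2)c(OCc2ccccc2)c1)OC#CB1OC(C)(C)C(C)(C)O1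
A2 | alternative 1 | tert-butyl{[(2S,3R)-2-[3,4-bis(benzyloxy)phenyl]-7-(4,4,5,5-tetramethyl-1,3,2-dioxaborolan-2-yl)-4-(trimethylsilyl)-2,3-dihydrobenzofuran-3-yl]methoxy}dimethylsilane (same trans arrangement as the 2S,3S acids) | C[Si](C)(C)c1ccc(B3OC(C)(C)C(C)(C)O3)c2c1[C@H](CO[Si](C)(C)C(C)(C)C)[C@@H](c1ccc(OCc3ccccc3)c(OCc3ccccc3)c1)O2
A3 | alternative 2 | methyl 2-[3-(benzyloxy)-2-hydroxyphenyl]-3-[3-(benzyloxy)-4-hydroxyphenyl]-3-hydroxypropanoate (stereoisomer mixture) | COC(=O)C(c1cccc(OCc2ccccc2)c1O)C(O)c1ccc(O)c(OCc2ccccc2)c1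
A4 | alternative 2 | methyl 2-[3-(benzyloxy)-2-hydroxyphenyl]-3-[3-(benzyloxy)-4-oxocyclohexa-2,5-dien-1-ylidene]propanoate (stereoisomer mixture) | COC(=O)C(C=C1C=CC(=O)C(OCc2ccccc2)=C1)c1cccc(OCc2ccccc2)c1O
A5 | alternative 2 | methyl (2S,3S)-7-(benzyloxy)-2-[3-(benzyloxy)-4-hydroxyphenyl]-2,3-dihydrobenzofuran-3-carboxylate | c1ccc(OCc3ccccc3)c2c1[C@H](C(=O)OC)[C@@H](c1ccc(O)c(OCc3ccccc3)c1)O2
A6 | alternative 3 | 4-(benzyloxy)-2-bromo-3-hydroxybenzaldehyde | O=Cc1ccc(OCc2ccccc2)c(O)c1Br
A7 | alternative 3 | tert-butyl{[(E)-3-[3,4-bis(benzyloxy)phenyl]prop-2-en-1-yl]oxy}dimethylsilane | CC(C)(C)[Si](C)(C)OC/C=C/c1ccc(OCc2ccccc2)c(OCc2ccccc2)c1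
A8 | alternative 3 | (2S,3R)-7-(benzyloxy)-2-[3,4-bis(benzyloxy)phenyl]-3-{[(tert-butyldimethylsilyl)oxy]methyl}-2,3-dihydrobenzofuran-4-carbaldehyde (same trans arrangement as the 2S,3S acids) | O=Cc1ccc(OCc3ccccc3)c2c1[C@H](CO[Si](C)(C)C(C)(C)C)[C@@H](c1ccc(OCc3ccccc3)c(OCc3ccccc3)c1)O2
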